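**Retrosynthetic overview**
- The target is the scopoletin 7‑O‑ether of a (2E,4R)‑4,7‑dihydroxy‑3,7‑dimethyloct‑2‑enyl chain. The last disconnection is the aryl allyl ether bond C7–O–C1', closed by a paired electrolysis between scopoletin and the E‑allylic triol.
- Triol ⇐ E‑enoate (ester reduction) ⇐ α‑hydroxy methyl ketone by a stabilised Wittig reaction (C2'=C3').
- Hydroxy ketone ⇐ Weinreb amide of a γ‑lactone acid plus three MeMgBr (the C3'–CH3 bond and both C7'–CH3 bonds in one flask).
- The C4' stereocenter is C2 of (R)‑5‑oxotetrahydrofuran‑2‑carboxylic acid (D‑glutamic acid pool) and is carried through unchanged.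
- Rings: none is built. The coumarin bicycle arrives intact with scopoletin in the last step; the lactone of the pool compound is opened in step 2.

Assumption: (R)‑5‑oxotetrahydrofuran‑2‑carboxylic acid (the lactone acid of the D‑glutamic acid pool) and scopoletin are bought as such.

**Route**

Step 1
Reactants: 1 (R)-5-oxotetrahydrofuran-2-carboxylic acid
Product: 3 (R)-N-methoxy-N-methyl-5-oxotetrahydrofuran-2-carboxamide, via acyl imidazole 2 (not isolated)
Conditions: CDI (1.1 equiv), CH2Cl2, 0 °C, 45 min; then MeNH(OMe)·HCl (1.3 equiv), 0 °C → rt, 12 h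
Reagents that add atoms: N,O-dimethylhydroxylamine hydrochloride, CNOC.Cl
Why: CDI-mediated amidation (Weinreb amide formation) through acyl imidazole 2 under neutral, cold conditions, so the α-oxygenated stereocenter bought in 1 is not epimerised and the lactone stays closed.

Step 2
Reactants: 3 (R)-N-methoxy-N-methyl-5-oxotetrahydrofuran-2-carboxamide
Product: 5 (3R)-3,6-dihydroxy-6-methylheptan-2-one, via magnesium hemiaminal chelate 4 (not isolated)
Conditions: MeMgBr (4.5 equiv), THF, −78 → 0 °C, 3 h; then aq. NH4Cl, 0 °C
Reagents that add atoms: methylmagnesium bromide, C[Mg]Br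
Why: Weinreb ketone synthesis merged with a double Grignard addition to the γ-lactone: the N-methoxy-N-methyl carbonyl takes up one methyl and is held as chelate 4 until the quench, while the lactone carbonyl takes up two methyls and opens to the tertiary alkoxide, so all three C–CH3 bonds form in one flask and the C–O stereocenter is not touched.

Step 3
Reactants: 5 (3R)-3,6-dihydroxy-6-methylheptan-2-one
Product: 6 ethyl (2E,4R)-4,7-dihydroxy-3,7-dimethyloct-2-enoate
Conditions: Ph3P=CHCO2Et (1.5 equiv), CH2Cl2, 40 °C, 36 h
Reagents that add atoms: ethyl (triphenylphosphoranylidene)acetate, CCOC(=O)C=P(c1ccccc1)(c1ccccc1)c1ccccc1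
Why: Wittig olefination with a stabilised ylide, which reacts readily with α-hydroxy ketones and places the ester trans to the branched carbinol carbon (E); the minor Z-isomer lactonises to a butenolide and is removed on silica, and no new stereocenter is formed.

Step 4
Reactants: 6 ethyl (2E,4R)-4,7-dihydroxy-3,7-dimethyloct-2-enoate
Product: 7 (2E,4R)-3,7-dimethyloct-2-ene-1,4,7-triol
Conditions: iBu2AlH (5 equiv), CH2Cl2/THF, −78 → −20 °C; then aq. KNaC4H4O6 (potassium sodium tartrate)
Reagents that add atoms: none
Why: Selective 1,2-reduction of the α,β-unsaturated ester to the primary allylic alcohol by diisobutylaluminium hydride (excess covers the two free hydroxyls), without conjugate reduction and without change of olefin geometry or stereocenter.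

Step 5
Reactants: 7 (2E,4R)-3,7-dimethyloct-2-ene-1,4,7-triol; 8 scopoletin (7-hydroxy-6-methoxy-2H-chromen-2-one)
Product: 10 7-{[(2E,4R)-4,7-dihydroxy-3,7-dimethyloct-2-en-1-yl]oxy}-6-methoxy-2H-chromen-2-one, via alkoxyphosphonium iodide 9 (not isolated)
Conditions: 8 (1.2 equiv), PPh3 (1.3 equiv), nBu4NI (0.3 equiv), 2,6-lutidine (1.0 equiv), nBu4NBF4 (0.1 M), MeCN/THF 3:1, rt; undivided cell, graphite anode, Pt cathode, 5 mA cm−2, 2.3 F mol−1
Reagents that add atoms: none
Why: Proposed new method: a paired, iodide-mediated electrolysis used as an azo-free Mitsunobu-type etherification, in which the anode oxidises catalytic iodide to I2 at a potential well below those of PPh3, the neutral phenol, the aryl ether and the alkene, I2 and PPh3 give Ph3PI+ I−, which turns the least hindered (primary allylic) hydroxyl of 7 into the alkoxyphosphonium ion 9, while the Pt cathode reduces the released protons (2,6-lutidinium, then the phenol O–H) to H2 and so delivers the phenoxide of 8, which displaces Ph3P=O from 9 by SN2 at C1' and leaves the E-olefin and the C4' stereocenter untouched; the closest known reaction types are the Garegg–Samuelsson/Appel activation of alcohols with Ph3P and halogen, the anodic halide-mediated Appel-type activation of alcohols, and the Mitsunobu aryl ether synthesis.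

**Compound list**
1 | (R)-5-oxotetrahydrofuran-2-carboxylic acid | OC(=O)[C@H]1CCC(=O)O1 | starting material
2 | (R)-5-(1H-imidazole-1-carbonyl)dihydrofuran-2(3H)-one (acyl imidazole) | O=C([C@H]1CCC(=O)O1)n1ccnc1 | intermediate
3 | (R)-N-methoxy-N-methyl-5-oxotetrahydrofuran-2-carboxamide | CON(C)C(=O)[C@H]1CCC(=O)O1 | intermediate
4 | tris(bromomagnesium) alkoxide of (3R)-2-[methoxy(methyl)amino]-6-methylheptane-2,3,6-triol (chelated tetrahedral adduct; C2 configuration not defined) | CC(O[Mg]Br)(N(C)OC)[C@H](O[Mg]Br)CCC(C)(C)O[Mg]Br | intermediate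
5 | (3R)-3,6-dihydroxy-6-methylheptan-2-one | CC(=O)[C@H](O)CCC(C)(C)O | intermediate
6 | ethyl (2E,4R)-4,7-dihydroxy-3,7-dimethyloct-2-enoate | CCOC(=O)/C=C(\C)[C@H](O)CCC(C)(C)O | intermediate
7 | (2E,4R)-3,7-dimethyloct-2-ene-1,4,7-triol | OC/C=C(\C)[C@H](O)CCC(C)(C)O | intermediate
8 | scopoletin (7-hydroxy-6-methoxy-2H-chromen-2-one) | COc1cc2ccc(=O)oc2cc1O | starting material
9 | {[(2E,4R)-4,7-dihydroxy-3,7-dimethyloct-2-en-1-yl]oxy}triphenylphosphonium iodide | C(/C=C(\C)[C@H](O)CCC(C)(C)O)O[P+](c1ccccc1)(c1ccccc1)c1ccccc1.[I-] | intermediate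
10 | 7-{[(2E,4R)-4,7-dihydroxy-3,7-dimethyloct-2-en-1-yl]oxy}-6-methoxy-2H-chromen-2-one | COc1cc2ccc(=O)oc2cc1OC/C=C(\C)[C@H](O)CCC(C)(C)O | target

**Step count and risks**

Total steps: 5. Longest linear sequence: 5 (from 1).

The three steps most likely to fail:

- **Step 5 (new method).** Risks are oxidation of the phenoxide at the anode, cathodic loss of the phosphonium ion, and competing activation of the C4' hydroxyl (cyclodehydration with the tertiary hydroxyl to a tetrahydrofuran). The fallback uses known chemistry, sets out from 7 and comes back at 10. Corey–Kim chlorination (N-chlorosuccinimide, Me2S, CH2Cl2, −20 °C), which is selective for the primary allylic hydroxyl, gives (5R,6E)-8-chloro-2,6-dimethyloct-6-ene-2,5-diol F1. Williamson etherification of this chloride with scopoletin 8 (K2CO3, cat. KI, acetone, 50 °C) gives 10.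

- **Step 3.** Risks are slow olefination of the hindered, partly hemiketalised α-hydroxy ketone, a poor E/Z ratio, and base-promoted enolisation (epimerisation) of 5. The fallback sets out from 5 and comes back at 6. Silylation of both hydroxyls (Et3SiOTf, 2,6-lutidine, CH2Cl2, 0 °C) gives (3R)-6-methyl-3,6-bis(triethylsilyloxy)heptan-2-one F2. Horner–Wadsworth–Emmons olefination with triethyl phosphonoacetate and NaH (THF, 0 °C → rt), which is E-selective for α-silyloxy methyl ketones, gives ethyl (2E,4R)-3,7-dimethyl-4,7-bis(triethylsilyloxy)oct-2-enoate F3. HF·pyridine (THF, 0 °C) removes both silyl groups and gives 6.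

- **Step 2.** Risks are incomplete double addition to the lactone (enolisation of the intermediate methyl ketone) and collapse of the chelate with over-addition at C2. The fallback sets out from 1 and comes back at 5, bypassing 3. The acid 1 is treated with MeLi (5 equiv, THF, −78 → 0 °C, inverse quench into cold aq. NH4Cl). Organolithium addition to the lithium carboxylate releases the methyl ketone only at the quench, while the lactone takes up two methyls. No new compound is isolated on this way (F0).

**Further compounds**
F1 | step 5 | (5R,6E)-8-chloro-2,6-dimethyloct-6-ene-2,5-diol | ClC/C=C(\C)[C@H](O)CCC(C)(C)O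
F2 | step 3 | (3R)-6-methyl-3,6-bis(triethylsilyloxy)heptan-2-one | CC(=O)[C@H](O[Si](CC)(CC)CC)CCC(C)(C)O[Si](CC)(CC)CC
F3 | step 3 | ethyl (2E,4R)-3,7-dimethyl-4,7-bis(triethylsilyloxy)oct-2-enoate | CCOC(=O)/C=C(\C)[C@H](O[Si](CC)(CC)CC)CCC(C)(C)O[Si](CC)(CC)CC
F0 | step 2 | none | none
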